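**Retrosynthetic overview**

1. The target comes from its C12 triethylsilyl ether by desilylation. The chlorocyclopentenone is the only ring and is formed once, in the last C–C bond-forming operation.
2. That ring comes from an acyclic alkenylstannane aldehyde and 2-chloro-2-(diethoxyphosphoryl)acetyl chloride. The C8–C9 bond is made by Stille acylation and the C10=C11 bond by intramolecular Horner–Wadsworth–Emmons olefination, in one pot (a formal [3+2] annulation).
3. Enabling feature: in the five-membered ring the two-carbon unit C9(=O)–C10(Cl) lies between two sp2 carbons, C8 (the exocyclic alkylidene carbon) and C11 (the ring CH), and both are bonded to the quaternary carbinol C12. An acyclic C12 carbinol carrying an alkenyl-metal at C8 and a non-enolisable aldehyde at C11 can therefore be closed by a C2 acyl-phosphonate linchpin. The C12 OH is propargylic to C8 and directs the tin there.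
4. The stannane comes from a 7-yne by hydroxyl-directed trans-hydrostannation (sets 7Z). The enyne comes from a terminal alkyne and an (E)-vinyl iodide by Sonogashira coupling (5E).
5. The alkyne comes from a 2,2-disubstituted epoxy alcohol. C12 is set by Sharpless epoxidation of a mono-silylated 2-methylenepropane-1,3-diol, and C13–C20 come from a (Z)-heptenyl cuprate (14Z).

Key step: step 13

Remark: locants C1–C20 in the text follow the prostanoid numbering of the target (C8 alkylidene carbon, C9 ketone, C10 chloro carbon, C11 ring CH, C12 carbinol); pentyllithium and [Cp*RuCl]4 are taken as purchasable.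

**Route**

Step 1
Reactants: 1 2-methylenepropane-1,3-diol
Product: 2 2-[(triethylsilyloxy)methyl]prop-2-en-1-ol
Conditions: NaH (1.0 equiv), THF, 0 °C; Et3SiCl (1.0 equiv), 0 °C to rt
Reagents that add atoms: chlorotriethylsilane, CC[Si](Cl)(CC)CC
Why: Mono-O-silylation through the sparingly soluble monosodium alkoxide (Williamson-type silyl ether formation) should differentiate the two equivalent hydroxymethyl arms; no stereocentre is involved.

Step 2
Reactants: 2 2-[(triethylsilyloxy)methyl]prop-2-en-1-ol
Product: 3 [(2R)-2-[(triethylsilyloxy)methyl]oxiran-2-yl]methanol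
Conditions: Ti(OiPr)4 (10 mol%), D-(−)-diethyl tartrate (12 mol%), t-BuOOH, 4 Å MS, CH2Cl2, −20 °C
Reagents that add atoms: tert-butyl hydroperoxide, CC(C)(C)OO
Why: Sharpless asymmetric epoxidation of a 2-substituted allylic alcohol, in which the titanium tartrate complex with the D-(−)-tartrate delivers oxygen to the face that gives the (R)-epoxide and so sets the future C12 centre; Payne rearrangement of 3 is degenerate and cannot erode it.

Step 3
Reactants: 3 [(2R)-2-[(triethylsilyloxy)methyl]oxiran-2-yl]methanol; 4 pentyllithium; 5 acetylene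
Product: 8 (2S,4Z)-2-[(triethylsilyloxy)methyl]dec-4-ene-1,2-diol, via lithium dipentylcuprate 6 (not isolated), via lithium di[(Z)-hept-1-enyl]cuprate 7 (not isolated)
Conditions: 4 (4 equiv), CuBr·SMe2 (2 equiv), Et2O, −35 °C; 5 (4 equiv), −50 to −25 °C; then lithium alkoxide of 3 (n-BuLi, THF, −78 °C), −25 to 0 °C; aq. NH4Cl/NH3
Reagents that add atoms: none
Why: syn-Carbocupration of acetylene should give the (Z)-heptenyl cuprate, and its SN2 opening of the epoxide at the only unsubstituted ring carbon (organocuprate epoxide opening) installs the 14Z chain with retention of alkene geometry and without touching the quaternary stereocentre.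

Step 4
Reactants: 8 (2S,4Z)-2-[(triethylsilyloxy)methyl]dec-4-ene-1,2-diol
Product: 9 (2R,4Z)-2-hydroxy-2-[(triethylsilyloxy)methyl]dec-4-enal
Conditions: SO3·pyridine, DMSO, iPr2NEt, CH2Cl2, 0 °C
Reagents that add atoms: none
Why: Parikh–Doering oxidation should take only the primary alcohol to the aldehyde, since the tertiary alcohol cannot be oxidised and activated DMSO, unlike periodinane or periodate oxidants, does not cleave the 1,2-diol; the aldehyde has no α-hydrogen.

Step 5
Reactants: 9 (2R,4Z)-2-hydroxy-2-[(triethylsilyloxy)methyl]dec-4-enal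
Product: 10 (3S,5Z)-3-[(triethylsilyloxy)methyl]undec-5-en-1-yn-3-ol
Conditions: Me3SiCHN2 (2.5 equiv), n-BuLi (2.4 equiv), THF, −78 °C; add 9; −78 to 0 °C; aq. NH4Cl
Reagents that add atoms: (trimethylsilyl)diazomethane, C[Si](C)(C)C=[N+]=[N-]
Why: Colvin rearrangement (addition of the lithiated silyldiazomethane, Peterson elimination, 1,2-hydride shift of the alkylidene carbene) should give the terminal alkyne under aprotic conditions that spare the primary silyl ether.

Step 6
Reactants: 11 methyl hex-5-ynoate
Product: 12 methyl (5E)-6-iodohex-5-enoate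
Conditions: Cp2Zr(H)Cl (1.2 equiv), THF, rt; I2, 0 °C
Reagents that add atoms: iodine, II
Why: syn-Hydrozirconation places zirconium on the terminal carbon, and stereoretentive iododezirconation should give the (E)-vinyl iodide that fixes the 5E geometry.

Step 7
Reactants: 10 (3S,5Z)-3-[(triethylsilyloxy)methyl]undec-5-en-1-yn-3-ol; 12 methyl (5E)-6-iodohex-5-enoate
Product: 13 methyl (5E,9S,11Z)-9-hydroxy-9-[(triethylsilyloxy)methyl]heptadeca-5,11-dien-7-ynoate
Conditions: Pd(PPh3)2Cl2 (3 mol%), CuI (6 mol%), Et3N, THF, rt
Reagents that add atoms: none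
Why: Sonogashira coupling should join the two fragments with retention of the (E)-iodide geometry and tolerates the free tertiary propargylic alcohol, the ester and the silyl ether.

Step 8
Reactants: 13 methyl (5E,9S,11Z)-9-hydroxy-9-[(triethylsilyloxy)methyl]heptadeca-5,11-dien-7-ynoate
Product: 14 methyl (5E,7Z,9R,11Z)-9-hydroxy-8-(tributylstannyl)-9-[(triethylsilyloxy)methyl]heptadeca-5,7,11-trienoate
Conditions: [Cp*RuCl]4 (2.5 mol%), Bu3SnH (1.1 equiv), CH2Cl2, rt
Reagents that add atoms: tributyltin hydride, CCCC[SnH](CCCC)CCCC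
Why: Hydroxyl-directed ruthenium-catalysed trans-hydrostannation: hydrogen bonding of the free tertiary OH to the Ru–Cl unit should steer tin to the alkyne carbon next to the carbinol (C8) while hydride adds anti, so tin ends cis to C6, the geometry that becomes 7Z.

Step 9
Reactants: 14 methyl (5E,7Z,9R,11Z)-9-hydroxy-8-(tributylstannyl)-9-[(triethylsilyloxy)methyl]heptadeca-5,7,11-trienoate
Product: 15 methyl (5E,7Z,9R,11Z)-8-(tributylstannyl)-9-(triethylsilyloxy)-9-[(triethylsilyloxy)methyl]heptadeca-5,7,11-trienoate
Conditions: Et3SiOTf, 2,6-lutidine, CH2Cl2, −78 to 0 °C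
Reagents that add atoms: triethylsilyl trifluoromethanesulfonate, CC[Si](CC)(CC)OS(=O)(=O)C(F)(F)F
Why: O-Silylation of the hindered tertiary alcohol with the silyl triflate masks the OH before the acylation chemistry, and the hindered pyridine base should prevent protodestannylation.

Step 10
Reactants: 15 methyl (5E,7Z,9R,11Z)-8-(tributylstannyl)-9-(triethylsilyloxy)-9-[(triethylsilyloxy)methyl]heptadeca-5,7,11-trienoate
Product: 16 methyl (5E,7Z,9R,11Z)-9-formyl-8-(tributylstannyl)-9-(triethylsilyloxy)heptadeca-5,7,11-trienoate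
Conditions: (COCl)2, DMSO, CH2Cl2, −78 to −40 °C; Et3N, −78 °C to rt
Reagents that add atoms: none
Why: Swern oxidation converts a primary triethylsilyl ether directly into the aldehyde (silyl transfer to chloride, then alkoxysulfonium ylide fragmentation), while the tertiary silyl ether and the alkenylstannane should survive; the aldehyde is non-enolisable.

Step 11
Reactants: 17 ethyl 2-chloro-2-(diethoxyphosphoryl)acetate
Product: 18 2-chloro-2-(diethoxyphosphoryl)acetic acid
Conditions: KOH (1.0 equiv), EtOH/H2O, 0 °C to rt; then aq. HCl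
Reagents that add atoms: potassium hydroxide, [K+].[OH-]
Why: Saponification (acyl-oxygen ester hydrolysis) should take only the carboxylic ester, which is far more electrophilic than the phosphonate esters.

Step 12
Reactants: 18 2-chloro-2-(diethoxyphosphoryl)acetic acid
Product: 19 2-chloro-2-(diethoxyphosphoryl)acetyl chloride
Conditions: (COCl)2, DMF (cat.), CH2Cl2, 0 °C to rt; used crude
Reagents that add atoms: oxalyl chloride, ClC(=O)C(Cl)=O
Why: Vilsmeier-type activation of the acid with oxalyl chloride and catalytic DMF should give the acid chloride under base-free conditions that avoid ketene formation.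

Step 13
Reactants: 16 methyl (5E,7Z,9R,11Z)-9-formyl-8-(tributylstannyl)-9-(triethylsilyloxy)heptadeca-5,7,11-trienoate; 19 2-chloro-2-(diethoxyphosphoryl)acetyl chloride
Product: 21 methyl (5E,7Z)-7-[(2R)-4-chloro-2-[(2Z)-oct-2-en-1-yl]-5-oxo-2-(triethylsilyloxy)cyclopent-3-en-1-ylidene]hept-5-enoate, via acyclic chloro ketophosphonate aldehyde 20 (not isolated)
Conditions: Pd2(dba)3 (5 mol%), P(2-furyl)3 (20 mol%), THF, 45 °C; then LiCl, iPr2NEt, MeCN, 0 °C to rt
Reagents that add atoms: none
Why: Zerovalent palladium inserts into the acyl C–Cl bond of 19, the alkenyl group of 16 is transferred from tin with retention and reductive elimination forms the C8–C9 bond of dienyl ketone 20 (Stille acylation); LiCl/iPr2NEt then deprotonates the doubly activated CHCl carbon of 20, the carbanion adds to the neighbouring aldehyde and the oxaphosphetane collapses to the C10=C11 bond with loss of diethyl phosphate (intramolecular Horner–Wadsworth–Emmons olefination). The closest known reaction types are the ketone synthesis from acid chlorides and alkenylstannanes and the cyclopentenone-forming intramolecular olefination of 2-oxoalkylphosphonates that carry a 1,4-related carbonyl group, here run in one pot as a formal [3+2] annulation. The single ring closes in the 5-(enolendo)-exo-trig mode, C10 attacking the exocyclic C11=O, so the new ring alkene can only be cis and both epimers of 20 at the CHCl carbon converge on one product. No stereocentre is created: C12 is quaternary and its aldehyde is non-enolisable, so the configuration from step 2 cannot be lost, and the 7Z geometry is the tin geometry of 16 carried over by stereoretentive transmetalation. The step needs C-acylation at the hindered C8 to outrun protodestannylation and ketene formation from 19 (hence no base until coupling is complete), palladium insertion into the acyl chloride in preference to the alkyl C–Cl bond, and olefination instead of Darzens-type epoxide closure, which the phosphonate secures and a simple chloromethyl ketone would not.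

Step 14
Reactants: 21 methyl (5E,7Z)-7-[(2R)-4-chloro-2-[(2Z)-oct-2-en-1-yl]-5-oxo-2-(triethylsilyloxy)cyclopent-3-en-1-ylidene]hept-5-enoate
Product: 22 chlorovulone III, methyl (5E,7Z)-7-[(2R)-4-chloro-2-hydroxy-2-[(2Z)-oct-2-en-1-yl]-5-oxocyclopent-3-en-1-ylidene]hept-5-enoate
Conditions: HF·pyridine, pyridine, THF, 0 °C
Reagents that add atoms: none
Why: Fluoride-mediated silyl ether cleavage under buffered, non-basic conditions should free the tertiary alcohol and leave the cross-conjugated chlorodienone, the methyl ester and all alkene geometries untouched.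

**Compound list**

1 | 2-methylenepropane-1,3-diol | C=C(CO)CO | starting material
2 | 2-[(triethylsilyloxy)methyl]prop-2-en-1-ol | C=C(CO)CO[Si](CC)(CC)CC | intermediate
3 | [(2R)-2-[(triethylsilyloxy)methyl]oxiran-2-yl]methanol | OC[C@]1(CO[Si](CC)(CC)CC)CO1 | intermediate
4 | pentyllithium | [Li]CCCCC | starting material
5 | acetylene | C#C | starting material
6 | lithium dipentylcuprate | [Li+].CCCCC[Cu-]CCCCC | intermediate
7 | lithium di[(Z)-hept-1-enyl]cuprate | [Li+].CCCCC/C=C\[Cu-]/C=C\CCCCC | intermediate
8 | (2S,4Z)-2-[(triethylsilyloxy)methyl]dec-4-ene-1,2-diol | CCCCC/C=C\C[C@](O)(CO)CO[Si](CC)(CC)CC | intermediate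
9 | (2R,4Z)-2-hydroxy-2-[(triethylsilyloxy)methyl]dec-4-enal | CCCCC/C=C\C[C@](O)(C=O)CO[Si](CC)(CC)CC | intermediate
10 | (3S,5Z)-3-[(triethylsilyloxy)methyl]undec-5-en-1-yn-3-ol | CCCCC/C=C\C[C@](O)(C#C)CO[Si](CC)(CC)CC | intermediate
11 | methyl hex-5-ynoate | COC(=O)CCCC#C | starting material
12 | methyl (5E)-6-iodohex-5-enoate | COC(=O)CCC/C=C/I | intermediate
13 | methyl (5E,9S,11Z)-9-hydroxy-9-[(triethylsilyloxy)methyl]heptadeca-5,11-dien-7-ynoate | CCCCC/C=C\C[C@](O)(C#C/C=C/CCCC(=O)OC)CO[Si](CC)(CC)CC | intermediate
14 | methyl (5E,7Z,9R,11Z)-9-hydroxy-8-(tributylstannyl)-9-[(triethylsilyloxy)methyl]heptadeca-5,7,11-trienoate | CCCCC/C=C\C[C@](O)(/C(=C/C=C/CCCC(=O)OC)[Sn](CCCC)(CCCC)CCCC)CO[Si](CC)(CC)CC | intermediate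
15 | methyl (5E,7Z,9R,11Z)-8-(tributylstannyl)-9-(triethylsilyloxy)-9-[(triethylsilyloxy)methyl]heptadeca-5,7,11-trienoate | CCCCC/C=C\C[C@](O[Si](CC)(CC)CC)(/C(=C/C=C/CCCC(=O)OC)[Sn](CCCC)(CCCC)CCCC)CO[Si](CC)(CC)CC | intermediate
16 | methyl (5E,7Z,9R,11Z)-9-formyl-8-(tributylstannyl)-9-(triethylsilyloxy)heptadeca-5,7,11-trienoate | CCCCC/C=C\C[C@](O[Si](CC)(CC)CC)(/C(=C/C=C/CCCC(=O)OC)[Sn](CCCC)(CCCC)CCCC)C=O | intermediate
17 | ethyl 2-chloro-2-(diethoxyphosphoryl)acetate (triethyl 2-chloro-2-phosphonoacetate) | CCOC(=O)C(Cl)P(=O)(OCC)OCC | starting material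
18 | 2-chloro-2-(diethoxyphosphoryl)acetic acid | CCOP(=O)(OCC)C(Cl)C(O)=O | intermediate
19 | 2-chloro-2-(diethoxyphosphoryl)acetyl chloride | CCOP(=O)(OCC)C(Cl)C(Cl)=O | intermediate
20 | methyl (5E,7Z,9S,11Z)-8-[2-chloro-2-(diethoxyphosphoryl)acetyl]-9-formyl-9-(triethylsilyloxy)heptadeca-5,7,11-trienoate, both epimers at the CHCl carbon | CCCCC/C=C\C[C@](O[Si](CC)(CC)CC)(/C(=C/C=C/CCCC(=O)OC)C(=O)C(Cl)P(=O)(OCC)OCC)C=O | intermediate
21 | methyl (5E,7Z)-7-[(2R)-4-chloro-2-[(2Z)-oct-2-en-1-yl]-5-oxo-2-(triethylsilyloxy)cyclopent-3-en-1-ylidene]hept-5-enoate | CCCCC/C=C\C[C@@]1(O[Si](CC)(CC)CC)C=C(Cl)C(=O)/C1=C\C=C\CCCC(=O)OC | intermediate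
22 | chlorovulone III, methyl (5E,7Z)-7-[(2R)-4-chloro-2-hydroxy-2-[(2Z)-oct-2-en-1-yl]-5-oxocyclopent-3-en-1-ylidene]hept-5-enoate | CCCCC/C=C\C[C@@]1(O)C=C(Cl)C(=O)/C1=C\C=C\CCCC(=O)OC | target

**Step count and risks**

Total step count: 14. Longest linear sequence: 11 steps (1–5, 7–10, 13, 14).

Steps most likely to fail:

1. Step 13. Tin-to-palladium transfer at the hindered C8 may be slow, so that protodestannylation and ketene formation from 19 compete, and the Z-dienone may isomerise before ring closure. Fallback, from 15: iododestannylation (I2, CH2Cl2, 0 °C) gives methyl (5E,7Z,9R,11Z)-8-iodo-9-(triethylsilyloxy)-9-[(triethylsilyloxy)methyl]heptadeca-5,7,11-trienoate F1. Palladium-catalysed hydroxycarbonylation (Pd(PPh3)4, CO, H2O, Et3N, DMF) gives the C8 carboxylic acid F2. Activation with carbonyldiimidazole and C-acylation of lithiated diethyl (chloromethyl)phosphonate (THF, −78 °C; the acyl imidazolide reacts in preference to the methyl ester) gives the bis-silylated chloro ketophosphonate F3, so the C9–C10 bond is made by Claisen-type acylation and C9 comes from CO. Swern oxidation of the primary silyl ether of F3 comes back to the route at 20, now isolated, which is closed to 21 with LiCl/iPr2NEt as in step 13.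

2. Step 8. The conjugated enyne, and the dienylstannane formed from it, may bind the ruthenium catalyst, and regiocontrol may be lost if the hydrogen bond to the tertiary OH is outweighed by the electronic bias of the enyne. Fallback, from 10: Pd(PPh3)4-catalysed syn-distannylation with hexabutylditin (toluene, 80 °C) gives (1Z,3R,5Z)-1,2-bis(tributylstannyl)-3-[(triethylsilyloxy)methyl]undeca-1,5-dien-3-ol F4. Site-selective Stille coupling of its less hindered terminal tin with 12 (Pd2(dba)3, AsPh3, CuI, DMF) comes back to the route at 14, with the same cis relation of the remaining tin and C6.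

3. Step 3. SN2 opening next to the quaternary alkoxide centre may be sluggish, so that thermal decomposition of the alkenyl cuprate and transfer of only part of the alkenyl ligand limit conversion. Fallback, from 3: opening of its lithium alkoxide with lithium hept-1-ynide and BF3·OEt2 (1-heptyne, n-BuLi, THF, −78 °C) gives (2S)-2-[(triethylsilyloxy)methyl]dec-4-yne-1,2-diol F5. Semi-hydrogenation (H2, Pd/CaCO3 poisoned with Pb(OAc)2, quinoline, EtOAc) comes back to the route at 8.

Further compounds
F1 | step 13 | methyl (5E,7Z,9R,11Z)-8-iodo-9-(triethylsilyloxy)-9-[(triethylsilyloxy)methyl]heptadeca-5,7,11-trienoate | CCCCC/C=C\C[C@](O[Si](CC)(CC)CC)(/C(I)=C/C=C/CCCC(=O)OC)CO[Si](CC)(CC)CC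
F2 | step 13 | methyl (5E,7Z,9S,11Z)-8-carboxy-9-(triethylsilyloxy)-9-[(triethylsilyloxy)methyl]heptadeca-5,7,11-trienoate | CCCCC/C=C\C[C@](O[Si](CC)(CC)CC)(/C(C(O)=O)=C/C=C/CCCC(=O)OC)CO[Si](CC)(CC)CC
F3 | step 13 | methyl (5E,7Z,9S,11Z)-8-[2-chloro-2-(diethoxyphosphoryl)acetyl]-9-(triethylsilyloxy)-9-[(triethylsilyloxy)methyl]heptadeca-5,7,11-trienoate | CCCCC/C=C\C[C@](O[Si](CC)(CC)CC)(/C(=C/C=C/CCCC(=O)OC)C(=O)C(Cl)P(=O)(OCC)OCC)CO[Si](CC)(CC)CC
F4 | step 8 | (1Z,3R,5Z)-1,2-bis(tributylstannyl)-3-[(triethylsilyloxy)methyl]undeca-1,5-dien-3-ol | CCCCC/C=C\C[C@](O)(/C(=C/[Sn](CCCC)(CCCC)CCCC)[Sn](CCCC)(CCCC)CCCC)CO[Si](CC)(CC)CC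
F5 | step 3 | (2S)-2-[(triethylsilyloxy)methyl]dec-4-yne-1,2-diol | CCCCCC#CC[C@](O)(CO)CO[Si](CC)(CC)CC
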